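## The problem

Gnetofuran A is a trans-2-aryl-3-hydroxymethyl-2,3-dihydrobenzofuran. Its benzo ring is fully differentiated: O1 at C7a, C3 at C3a, hydrogen at C4 and C6, an (E)-3,5-dihydroxystyryl group at C5 and a methoxy group at C7. The only stereocentres are the adjacent C2 (R, bearing O1 and the 4-hydroxy-3-methoxyphenyl group) and C3 (S, bearing CH2OH). C2 is a benzylic ether carbon para to a phenol, so it can ionise in acid or open to a para-quinone methide in base and reclose. The trans isomer is the more stable one, so C3 can correct C2 but nothing can correct C3. The absolute configuration therefore has to be lodged at C3 and carried there untouched. Three phenols, an electron-rich (E)-stilbene and a primary alcohol exclude hydrogenolysis, strong oxidants, strong Lewis acids and any late electrophilic halogenation, so the stilbene must come late. The C5 and C7 substituents are meta to each other with hydrogen between and beside them, which is exactly the pattern a regioselective alkyne cyclotrimerisation gives. The enabling feature is that O1, C2 and C3 form a three-atom bridge between C7a and C3a. Read backwards, the bicycle is a 1,6-diyne (an alkynyl ether C7a≡C7 and a carbon alkyne C3a≡C4 joined through O1–C2–C3) plus a two-carbon alkyne that supplies C5 and C6, and both stereocentres sit in the tether.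

## Retrosynthesis

**Unmasking (29 from 28).** No skeletal bond is cut. Target 29 is traced to 28, which carries three methoxymethyl ethers on the phenols and a tert-butyldimethylsilyl ether on the primary alcohol. Acetal protection is preferred to aryl silyl ethers because an earlier step runs in hot carbonate/methanol, and to benzyl ethers because hydrogenolysis would reduce the stilbene. One acidic step removes all four groups, and acid can move C2 only toward the trans arrangement that C3 dictates. The forward step must not solvolyse C2 or damage the stilbene.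

**Stilbene (28 from 23 and 26).** The C=C bond is cut to aldehyde 23 and benzylic phosphonate 26. Cutting the aryl–vinyl bond instead (Heck) would need a C5 halide carried beside the C7 iodide of 20. A Wittig reaction would give E/Z mixtures. The Horner–Wadsworth–Emmons reaction is E-selective, and its aldehyde comes from the ester that the cycloaddition partner delivers. The alkene is introduced after the iodination step, which it would not survive. Phosphonate 26 comes from 3,5-dihydroxybenzyl alcohol 24 through 25.

**C5 and C7 adjustment (23 from 19 through 22, 21, 20).** Aldehyde 23 comes from ester 21 by reduction to 22 and benzylic oxidation. The C7 methoxy group of 21 cannot be present on the alkyne, because a 1,2-dialkoxyalkyne is not a workable building block, so C7 needs a placeholder. A boryl group would be the most direct latent oxygen. It is not used for two reasons: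
- An alkynylboronate cannot be installed on the lithium alkynyl ether in the presence of a free terminal alkyne, which would be metalated and borylated as well.
- It would not survive the basic methanolysis that unmasks a silyl-capped alkyne.

A triethylsilyl group meets every demand. It is put on the acetylide, outlasts removal of a trimethylsilyl cap, is bulky enough to steer the cycloaddition, and sits ortho to O1 in 19, where ipso-iodination to 20 is strongly favoured. Copper-mediated etherification then gives 21.

**Key disconnection (19 from 17 and 18).** Cutting C3a–C7a, C4–C5 and C6–C7 gives diyne 17 and methyl propiolate 18. The neighbouring single cuts (O1–C2 by etherification, C3–C3a by arylation) each start from a pre-made 1,2,3,5-tetrasubstituted benzene. The triple cut builds that pattern from three alkynes, removes both rings at once and leaves the stereocentres in an open chain. The forward reaction must put the ester at C5 and not C6, must favour cross- over homo-coupling, and must run at room temperature because 17 is a thermally labile benzylic alkynyl ether.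

**Alkynyl ether (17 from 16, 13, 11).** The O1–C7a bond and the C7–Si bond are cut. Alcohol 11 adds to dichloroacetylene (from trichloroethylene) to give dichlorovinyl ether 13. Elimination and chlorine–lithium exchange give a lithium alkynyl ether that is silylated to 16. The trimethylsilyl cap on the carbon alkyne keeps that alkyne out of the organolithium chemistry, and its selective removal then gives 17. This ordering is the only one in which the two alkyne termini end up differentiated (H at the future C4, silicon at the future C7).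

**Stereocentres (11 from 7 and 9).** The C2–C3 bond is cut between aldehyde 9 and a chiral allenylzinc reagent derived from propargylic mesylate 7. This sets both stereocentres in one step: the future C3 by chirality transfer from 7, the future C2 by the cyclic transition state (anti). An aldol route would need three or four further steps to convert a carbonyl into the alkyne.

**Building blocks.** Mesylate 7 comes from (R)-alcohol 6, made by asymmetric transfer hydrogenation of ynone 5. Ynone 5 comes from trimethylsilylacetylene 1 and silyloxyacetaldehyde 2 through racemic alcohol 4. Aldehyde 9 is vanillin 8 protected as its methoxymethyl ether.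

## Roads not taken

Alternative 1: Oxidative ring contraction of a flavanone.
- **Cut and key step.** The C3–C3a bond is made by a 1,2-shift. Flavanone A1 is treated with PhI(OAc)2 (trivalent iodine) and sulfuric acid in trimethyl orthoformate. The enol ether is iodinated at C3 and the fused aryl carbon migrates from the carbonyl carbon to C3, which contracts the pyranone and turns the old carbonyl carbon into the methyl ester of trans product A2.
- **Merits.** A1 is two or three steps from simple aromatic building blocks. The substituents at C5 (bromide, a Heck handle) and C7 are bought rather than made. The ester is one reduction away from CH2OH. The whole route would be clearly shorter than the chosen one.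
- **Weak points.** The only source of absolute configuration is C2 of A1, a centre that opens reversibly by retro-oxa-Michael reaction and must survive a strongly acidic oxidation; the deactivating mesylate on the phenol is there for that reason. Dehydrogenation to the flavone and 2,3-aryl shift compete with contraction.
- **Comparison.** Alternative 1 wins on step count and cost. The chosen plan sets against it that chirality resides at C3, the centre that cannot epimerise, and that no stereocentre passes through ionising conditions until the last step, where thermodynamics favour the right isomer.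

Alternative 2: Three-component dearomative coupling.
- **Cut and key step.** C2–C1′ and C3–C(allyl) are cut across the furan double bond. Benzofuran A3 is lithiated at C2 and added to aryl boronic ester A4. A chiral allylpalladium complex from Pd2(dba)3 (zerovalent palladium) and allyl acetate A5 alkylates C3 while the aryl group shifts from boron to C2, giving A6 with aryl and allyl trans.
- **Merits.** It is convergent, starts from flat achiral components and creates both stereocentres in one catalytic enantioselective step. In this respect it is better than the chosen plan.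
- **Weak points.** C2 of A6 is a fully substituted α-oxy benzylic boronate that must be protodeboronated with defined stereochemistry without elimination to the aromatic benzofuran. The allyl group has one carbon too many, so it needs isomerisation, ozonolysis and reduction before the stilbene can be present. The aldehyde must travel as an acetal.
- **Comparison.** After the key step about seven operations remain, so the overall length is similar to the chosen route. The chosen plan offers the correct carbon count and oxidation level at C3 from the start and no stereospecific C–B to C–H exchange at a tertiary centre.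

Alternative 3: Oxidative etherification through a para-quinone methide.
- **Cut and key step.** O1–C2 is cut. Ag2O (monovalent silver) oxidises the 4-hydroxy-3-methoxybenzyl unit of open-chain bisphenol A7 to a para-quinone methide. The neighbouring phenol adds to its exocyclic carbon and closes the ring trans to the C3 substituent, giving A8.
- **Merits.** It is biomimetic and short, and needs no protection of the guaiacyl phenol. C3 controls C2 exactly as in the chosen plan. The bromide is a Heck handle.
- **Weak points.** The quinone methide carries a doubly benzylic hydrogen at C3 and can tautomerise to a styrene, which erases the only stereocentre. The cyclising phenol is itself an oxidisable 2-methoxyphenol. A kinetic cis/trans mixture is possible, and silver is used stoichiometrically.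
- **Comparison.** Alternative 3 is as short as Alternative 1 and equal to the chosen plan in stereochemical logic. The chosen plan never places C3 next to a quinoid or cationic centre while its configuration is still at stake.

Key step: step 10

Assumption: the (S,S) transfer-hydrogenation catalyst places the alkynyl group of ynone 5 where it places the aryl group of an aryl ketone, and the allenylzinc sequence proceeds with overall inversion at the propargylic carbon; if either sense is opposite, the enantiomeric catalyst is used in step 3.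

Step 1
Reactants: 1 trimethylsilylacetylene; 2 (tert-butyldimethylsilyloxy)acetaldehyde
Product: 4 rac-1-(tert-butyldimethylsilyloxy)-4-(trimethylsilyl)but-3-yn-2-ol, via lithium (trimethylsilyl)acetylide 3 (not isolated)
Conditions: n-BuLi, THF, −78 °C; then 2, −78 to −20 °C; aq. NH4Cl
Reagents that add atoms: none
Why: Deprotonation of the terminal alkyne and 1,2-addition of the acetylide to the aldehyde; the racemate is acceptable because the stereocentre is erased and reset in steps 2 and 3.

Step 2
Reactants: 4 rac-1-(tert-butyldimethylsilyloxy)-4-(trimethylsilyl)but-3-yn-2-ol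
Product: 5 1-(tert-butyldimethylsilyloxy)-4-(trimethylsilyl)but-3-yn-2-one
Conditions: Dess–Martin periodinane, NaHCO3, CH2Cl2, 0 °C to rt
Reagents that add atoms: none
Why: Dess–Martin oxidation of a propargylic alcohol under buffered conditions leaves the silyl ether and the alkynylsilane intact.

Step 3
Reactants: 5 1-(tert-butyldimethylsilyloxy)-4-(trimethylsilyl)but-3-yn-2-one
Product: 6 (R)-1-(tert-butyldimethylsilyloxy)-4-(trimethylsilyl)but-3-yn-2-ol
Conditions: RuCl[(S,S)-TsDPEN](p-cymene) (divalent ruthenium, 1 mol %), KOH (2 mol %), i-PrOH, rt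
Reagents that add atoms: none
Why: Noyori asymmetric transfer hydrogenation of an alkynyl ketone reduces the carbonyl in preference to the triple bond; with the alkynyl group in the site of an aryl group the (S,S) catalyst should give the (R) carbinol.

Step 4
Reactants: 6 (R)-1-(tert-butyldimethylsilyloxy)-4-(trimethylsilyl)but-3-yn-2-ol
Product: 7 (R)-1-(tert-butyldimethylsilyloxy)-4-(trimethylsilyl)but-3-yn-2-yl methanesulfonate
Conditions: MsCl, Et3N, CH2Cl2, −78 to 0 °C
Reagents that add atoms: methanesulfonyl chloride, CS(=O)(=O)Cl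
Why: O-sulfonylation with retention at carbon; the propargylic mesylate is used without storage.

Step 5
Reactants: 8 vanillin
Product: 9 3-methoxy-4-(methoxymethoxy)benzaldehyde
Conditions: MOMCl, i-Pr2NEt, CH2Cl2, 0 °C to rt
Reagents that add atoms: chloromethyl methyl ether, COCCl
Why: O-alkylation of the phenol; the acetal ether tolerates organozinc, organolithium, hydride, iodine monochloride and hot carbonate in methanol, and leaves with acid at the end.

Step 6
Reactants: 7 (R)-1-(tert-butyldimethylsilyloxy)-4-(trimethylsilyl)but-3-yn-2-yl methanesulfonate; 9 3-methoxy-4-(methoxymethoxy)benzaldehyde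
Product: 11 (1R,2S)-2-[(tert-butyldimethylsilyloxy)methyl]-1-[3-methoxy-4-(methoxymethoxy)phenyl]-4-(trimethylsilyl)but-3-yn-1-ol, via allenylzinc reagent 10 (not isolated)
Conditions: Pd(OAc)2 (divalent palladium, 5 mol %), PPh3 (5 mol %), Et2Zn (3 equiv), THF, −78 to −20 °C
Reagents that add atoms: none
Why: Marshall propargylation: zerovalent palladium formed in situ displaces the mesylate anti (SN2′), transmetalation with retention gives allenylzinc 10, and cyclic SE2′ addition with the aryl group equatorial gives the anti alcohol; C2 of the chain (later C3) is set by chirality transfer from 7 with overall inversion, C1 (later C2) by the chair-like transition state.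

Step 7
Reactants: 11 (1R,2S)-2-[(tert-butyldimethylsilyloxy)methyl]-1-[3-methoxy-4-(methoxymethoxy)phenyl]-4-(trimethylsilyl)but-3-yn-1-ol
Product: 13 (1R,2S)-2-[(tert-butyldimethylsilyloxy)methyl]-1-[(E)-1,2-dichlorovinyloxy]-1-[3-methoxy-4-(methoxymethoxy)phenyl]-4-(trimethylsilyl)but-3-yne, via potassium alkoxide 12 (not isolated)
Conditions: KH, THF, 0 °C; then Cl2C=CHCl, −50 °C to rt
Reagents that add atoms: trichloroethylene, ClC=C(Cl)Cl
Why: The alkoxide adds anti to dichloroacetylene generated in situ and the vinyl anion is protonated, giving the (E)-dichlorovinyl ether without touching the carbinol centre; the C-silylated alkyne has no acidic hydrogen.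

Step 8
Reactants: 13 (1R,2S)-2-[(tert-butyldimethylsilyloxy)methyl]-1-[(E)-1,2-dichlorovinyloxy]-1-[3-methoxy-4-(methoxymethoxy)phenyl]-4-(trimethylsilyl)but-3-yne
Product: 16 (1R,2S)-2-[(tert-butyldimethylsilyloxy)methyl]-1-[3-methoxy-4-(methoxymethoxy)phenyl]-1-[(triethylsilyl)ethynyloxy]-4-(trimethylsilyl)but-3-yne, via chloroalkynyl ether 14 (not isolated), via lithium alkynyl ether 15 (not isolated)
Conditions: n-BuLi (2.3 equiv), THF, −78 to −50 °C; then Et3SiCl, −78 to 0 °C
Reagents that add atoms: chlorotriethylsilane, CC[Si](Cl)(CC)CC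
Why: Dehydrochlorination to 14 and chlorine–lithium exchange give lithium alkynyl ether 15, which is silylated on carbon; the trimethylsilyl cap on the other alkyne makes this C-silylation site-specific.

Step 9
Reactants: 16 (1R,2S)-2-[(tert-butyldimethylsilyloxy)methyl]-1-[3-methoxy-4-(methoxymethoxy)phenyl]-1-[(triethylsilyl)ethynyloxy]-4-(trimethylsilyl)but-3-yne
Product: 17 (1R,2S)-2-[(tert-butyldimethylsilyloxy)methyl]-1-[3-methoxy-4-(methoxymethoxy)phenyl]-1-[(triethylsilyl)ethynyloxy]but-3-yne
Conditions: K2CO3 (0.2 equiv), MeOH–THF, 0 °C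
Reagents that add atoms: none
Why: Base-catalysed methanolysis of alkynylsilanes is markedly faster for trimethylsilyl than for triethylsilyl, so only the carbon alkyne should be unmasked; alkynyl ethers are stable to base, and the cold conditions avoid sigmatropic rearrangement of the benzylic alkynyl ether.

Step 10
Reactants: 17 (1R,2S)-2-[(tert-butyldimethylsilyloxy)methyl]-1-[3-methoxy-4-(methoxymethoxy)phenyl]-1-[(triethylsilyl)ethynyloxy]but-3-yne; 18 methyl propiolate
Product: 19 methyl (2R,3S)-3-[(tert-butyldimethylsilyloxy)methyl]-2-[3-methoxy-4-(methoxymethoxy)phenyl]-7-(triethylsilyl)-2,3-dihydrobenzofuran-5-carboxylate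
Conditions: Cp*RuCl(cod) (divalent ruthenium, 5–10 mol %), 18 (3 equiv, slow addition), ClCH2CH2Cl, rt
Reagents that add atoms: none
Why: Cp*RuCl, freed from cyclooctadiene, couples the two alkynes of 17 oxidatively to a bicyclic ruthenacycle, which forms C3a–C7a and closes the dihydrofuran ring as the five-membered ring fused to the metallacycle; insertion of 18 at the unsubstituted α-carbon (C4) and reductive elimination form C4–C5 and C6–C7 and close the benzene ring. The closest known reaction type is the Cp*RuCl-catalysed cocyclisation of unsymmetrical ether-, amine- and ynamide-tethered 1,6-diynes with terminal alkynes at room temperature, and alkoxy(silyl)alkynes are established cyclotrimerisation partners. No stereocentre is formed: C2 and C3 lie in the tether, take part in no bond change, and the anti (1R,2S) chain becomes the trans (2R,3S) ring. The step needs regioselectivity (ester at C5, meta to C7), which the triethylsilyl group secures by blocking its own α-carbon and keeping the ester of the incoming alkyne away, so that the substituted carbon of 18 bonds to C4. It needs cross- over homo-coupling, which intramolecular diyne coupling and slow addition of 18 secure. It must outrun the thermal [3,3] shift of the benzylic alkynyl ether, which the room-temperature activity of this catalyst allows.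

Step 11
Reactants: 19 methyl (2R,3S)-3-[(tert-butyldimethylsilyloxy)methyl]-2-[3-methoxy-4-(methoxymethoxy)phenyl]-7-(triethylsilyl)-2,3-dihydrobenzofuran-5-carboxylate
Product: 20 methyl (2R,3S)-3-[(tert-butyldimethylsilyloxy)methyl]-7-iodo-2-[3-methoxy-4-(methoxymethoxy)phenyl]-2,3-dihydrobenzofuran-5-carboxylate
Conditions: ICl (1.05 equiv), NaHCO3, CH2Cl2, −78 to −30 °C; aq. Na2S2O3
Reagents that add atoms: iodine monochloride, ClI
Why: Electrophilic ipso-iododesilylation: C7 is ortho to O1 and silicon leaves far faster than a proton from any other ring position, so iodine should enter only where the silyl group was; low temperature protects the electron-rich aryl ring.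

Step 12
Reactants: 20 methyl (2R,3S)-3-[(tert-butyldimethylsilyloxy)methyl]-7-iodo-2-[3-methoxy-4-(methoxymethoxy)phenyl]-2,3-dihydrobenzofuran-5-carboxylate
Product: 21 methyl (2R,3S)-3-[(tert-butyldimethylsilyloxy)methyl]-7-methoxy-2-[3-methoxy-4-(methoxymethoxy)phenyl]-2,3-dihydrobenzofuran-5-carboxylate
Conditions: CuI (monovalent copper, 10 mol %), 3,4,7,8-tetramethyl-1,10-phenanthroline (20 mol %), Cs2CO3, MeOH–toluene, 80 °C
Reagents that add atoms: methanol, CO
Why: Copper-catalysed Ullmann-type etherification of an aryl iodide with methanol; ester exchange is degenerate, acetal and alkyl silyl ether are base-stable, and neither stereocentre is acidic because the ester is meta to C3a.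

Step 13
Reactants: 21 methyl (2R,3S)-3-[(tert-butyldimethylsilyloxy)methyl]-7-methoxy-2-[3-methoxy-4-(methoxymethoxy)phenyl]-2,3-dihydrobenzofuran-5-carboxylate
Product: 22 [(2R,3S)-3-[(tert-butyldimethylsilyloxy)methyl]-7-methoxy-2-[3-methoxy-4-(methoxymethoxy)phenyl]-2,3-dihydrobenzofuran-5-yl]methanol
Conditions: i-Bu2AlH (2.5 equiv), CH2Cl2, −78 to 0 °C; aq. potassium sodium tartrate
Reagents that add atoms: none
Why: Hydride reduction of the aryl ester to the benzylic alcohol; acetal, silyl ether and aryl ethers are inert at this temperature.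

Step 14
Reactants: 22 [(2R,3S)-3-[(tert-butyldimethylsilyloxy)methyl]-7-methoxy-2-[3-methoxy-4-(methoxymethoxy)phenyl]-2,3-dihydrobenzofuran-5-yl]methanol
Product: 23 (2R,3S)-3-[(tert-butyldimethylsilyloxy)methyl]-7-methoxy-2-[3-methoxy-4-(methoxymethoxy)phenyl]-2,3-dihydrobenzofuran-5-carbaldehyde
Conditions: MnO2 (tetravalent manganese, excess), CH2Cl2, rt
Reagents that add atoms: none
Why: MnO2 oxidises the electron-rich benzylic alcohol to the aldehyde and stops there; no other free alcohol is present.

Step 15
Reactants: 24 3,5-dihydroxybenzyl alcohol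
Product: 25 3,5-bis(methoxymethoxy)benzyl alcohol
Conditions: MOMCl (2.2 equiv), K2CO3, acetone, 0 °C to rt
Reagents that add atoms: chloromethyl methyl ether, COCCl
Why: Carbonate deprotonates only the phenols, so O-alkylation leaves the benzylic alcohol free.

Step 16
Reactants: 25 3,5-bis(methoxymethoxy)benzyl alcohol
Product: 26 diethyl [3,5-bis(methoxymethoxy)benzyl]phosphonate
Conditions: ZnI2 (1.5 equiv), P(OEt)3 (3 equiv), toluene, reflux
Reagents that add atoms: triethyl phosphite, CCOP(OCC)OCC
Why: Zinc iodide-mediated one-flask Michaelis–Arbuzov-type conversion of an electron-rich benzylic alcohol into the phosphonate; it avoids an isolated benzylic halide and tolerates the acetal ethers.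

Step 17
Reactants: 26 diethyl [3,5-bis(methoxymethoxy)benzyl]phosphonate; 23 (2R,3S)-3-[(tert-butyldimethylsilyloxy)methyl]-7-methoxy-2-[3-methoxy-4-(methoxymethoxy)phenyl]-2,3-dihydrobenzofuran-5-carbaldehyde
Product: 28 (2R,3S)-5-{(E)-2-[3,5-bis(methoxymethoxy)phenyl]vinyl}-3-[(tert-butyldimethylsilyloxy)methyl]-7-methoxy-2-[3-methoxy-4-(methoxymethoxy)phenyl]-2,3-dihydrobenzofuran, via potassium phosphonate carbanion 27 (not isolated)
Conditions: KN(SiMe3)2, THF, 0 °C; then 23, 0 °C to rt
Reagents that add atoms: none
Why: Horner–Wadsworth–Emmons olefination of a non-enolisable aryl aldehyde; reversible addition and elimination through the less crowded oxaphosphetane give the (E)-stilbene.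

Step 18
Reactants: 28 (2R,3S)-5-{(E)-2-[3,5-bis(methoxymethoxy)phenyl]vinyl}-3-[(tert-butyldimethylsilyloxy)methyl]-7-methoxy-2-[3-methoxy-4-(methoxymethoxy)phenyl]-2,3-dihydrobenzofuran
Product: 29 gnetofuran A, (2R,3S)-5-[(E)-2-(3,5-dihydroxyphenyl)vinyl]-2-(4-hydroxy-3-methoxyphenyl)-3-(hydroxymethyl)-7-methoxy-2,3-dihydrobenzofuran
Conditions: HCl (3 M aq.), MeOH–THF, 40 °C
Reagents that add atoms: none
Why: Acid-catalysed acetal exchange removes the three methoxymethyl groups and solvolyses the primary silyl ether in one operation; C2, the only centre acid could ionise, can only return to the more stable trans arrangement dictated by C3.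

## Compound list

1 | trimethylsilylacetylene | C#C[Si](C)(C)C | starting material
2 | (tert-butyldimethylsilyloxy)acetaldehyde | CC(C)(C)[Si](C)(C)OCC=O | starting material
3 | lithium (trimethylsilyl)acetylide | [Li]C#C[Si](C)(C)C | intermediate
4 | rac-1-(tert-butyldimethylsilyloxy)-4-(trimethylsilyl)but-3-yn-2-ol | CC(C)(C)[Si](C)(C)OCC(O)C#C[Si](C)(C)C | intermediate
5 | 1-(tert-butyldimethylsilyloxy)-4-(trimethylsilyl)but-3-yn-2-one | CC(C)(C)[Si](C)(C)OCC(=O)C#C[Si](C)(C)C | intermediate
6 | (R)-1-(tert-butyldimethylsilyloxy)-4-(trimethylsilyl)but-3-yn-2-ol | CC(C)(C)[Si](C)(C)OC[C@H](O)C#C[Si](C)(C)C | intermediate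
7 | (R)-1-(tert-butyldimethylsilyloxy)-4-(trimethylsilyl)but-3-yn-2-yl methanesulfonate | CC(C)(C)[Si](C)(C)OC[C@H](OS(C)(=O)=O)C#C[Si](C)(C)C | intermediate
8 | vanillin | COc1cc(C=O)ccc1O | starting material
9 | 3-methoxy-4-(methoxymethoxy)benzaldehyde | COc1cc(C=O)ccc1OCOC | intermediate
10 | (aR)-[4-(tert-butyldimethylsilyloxy)-1-(trimethylsilyl)buta-1,2-dien-1-yl](ethyl)zinc | CC[Zn]C([Si](C)(C)C)=[C@]=C([H])CO[Si](C)(C)C(C)(C)C | intermediate
11 | (1R,2S)-2-[(tert-butyldimethylsilyloxy)methyl]-1-[3-methoxy-4-(methoxymethoxy)phenyl]-4-(trimethylsilyl)but-3-yn-1-ol (anti) | COc1cc([C@H](O)[C@@H](C#C[Si](C)(C)C)CO[Si](C)(C)C(C)(C)C)ccc1OCOC | intermediate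
12 | potassium alkoxide of 11 | COc1cc([C@H]([O-])[C@@H](C#C[Si](C)(C)C)CO[Si](C)(C)C(C)(C)C)ccc1OCOC.[K+] | intermediate
13 | (E)-1,2-dichlorovinyl ether of 11, (1R,2S) | COc1cc([C@H](O/C(Cl)=C\Cl)[C@@H](C#C[Si](C)(C)C)CO[Si](C)(C)C(C)(C)C)ccc1OCOC | intermediate
14 | chloroethynyl ether of 11, (1R,2S) | COc1cc([C@H](OC#CCl)[C@@H](C#C[Si](C)(C)C)CO[Si](C)(C)C(C)(C)C)ccc1OCOC | intermediate
15 | lithioethynyl ether of 11, (1R,2S) | COc1cc([C@H](OC#C[Li])[C@@H](C#C[Si](C)(C)C)CO[Si](C)(C)C(C)(C)C)ccc1OCOC | intermediate
16 | (1R,2S)-2-[(tert-butyldimethylsilyloxy)methyl]-1-[3-methoxy-4-(methoxymethoxy)phenyl]-1-[(triethylsilyl)ethynyloxy]-4-(trimethylsilyl)but-3-yne | COc1cc([C@H](OC#C[Si](CC)(CC)CC)[C@@H](C#C[Si](C)(C)C)CO[Si](C)(C)C(C)(C)C)ccc1OCOC | intermediate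
17 | (1R,2S)-2-[(tert-butyldimethylsilyloxy)methyl]-1-[3-methoxy-4-(methoxymethoxy)phenyl]-1-[(triethylsilyl)ethynyloxy]but-3-yne | COc1cc([C@H](OC#C[Si](CC)(CC)CC)[C@@H](C#C)CO[Si](C)(C)C(C)(C)C)ccc1OCOC | intermediate
18 | methyl propiolate | C#CC(=O)OC | starting material
19 | methyl (2R,3S)-3-[(tert-butyldimethylsilyloxy)methyl]-2-[3-methoxy-4-(methoxymethoxy)phenyl]-7-(triethylsilyl)-2,3-dihydrobenzofuran-5-carboxylate | COc1cc([C@@H]2Oc3c([Si](CC)(CC)CC)cc(C(=O)OC)cc3[C@H]2CO[Si](C)(C)C(C)(C)C)ccc1OCOC | intermediate
20 | methyl (2R,3S)-3-[(tert-butyldimethylsilyloxy)methyl]-7-iodo-2-[3-methoxy-4-(methoxymethoxy)phenyl]-2,3-dihydrobenzofuran-5-carboxylate | COc1cc([C@@H]2Oc3c(I)cc(C(=O)OC)cc3[C@H]2CO[Si](C)(C)C(C)(C)C)ccc1OCOC | intermediate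
21 | methyl (2R,3S)-3-[(tert-butyldimethylsilyloxy)methyl]-7-methoxy-2-[3-methoxy-4-(methoxymethoxy)phenyl]-2,3-dihydrobenzofuran-5-carboxylate | COc1cc([C@@H]2Oc3c(OC)cc(C(=O)OC)cc3[C@H]2CO[Si](C)(C)C(C)(C)C)ccc1OCOC | intermediate
22 | [(2R,3S)-3-[(tert-butyldimethylsilyloxy)methyl]-7-methoxy-2-[3-methoxy-4-(methoxymethoxy)phenyl]-2,3-dihydrobenzofuran-5-yl]methanol | COc1cc([C@@H]2Oc3c(OC)cc(CO)cc3[C@H]2CO[Si](C)(C)C(C)(C)C)ccc1OCOC | intermediate
23 | (2R,3S)-3-[(tert-butyldimethylsilyloxy)methyl]-7-methoxy-2-[3-methoxy-4-(methoxymethoxy)phenyl]-2,3-dihydrobenzofuran-5-carbaldehyde | COc1cc([C@@H]2Oc3c(OC)cc(C=O)cc3[C@H]2CO[Si](C)(C)C(C)(C)C)ccc1OCOC | intermediate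
24 | 3,5-dihydroxybenzyl alcohol | OCc1cc(O)cc(O)c1 | starting material
25 | 3,5-bis(methoxymethoxy)benzyl alcohol | COCOc1cc(CO)cc(OCOC)c1 | intermediate
26 | diethyl [3,5-bis(methoxymethoxy)benzyl]phosphonate | CCOP(=O)(Cc1cc(OCOC)cc(OCOC)c1)OCC | intermediate
27 | potassium salt of the benzylic carbanion of 26 | CCOP(=O)([CH-]c1cc(OCOC)cc(OCOC)c1)OCC.[K+] | intermediate
28 | (2R,3S)-5-{(E)-2-[3,5-bis(methoxymethoxy)phenyl]vinyl}-3-[(tert-butyldimethylsilyloxy)methyl]-7-methoxy-2-[3-methoxy-4-(methoxymethoxy)phenyl]-2,3-dihydrobenzofuran | COc1cc([C@@H]2Oc3c(OC)cc(/C=C/c4cc(OCOC)cc(OCOC)c4)cc3[C@H]2CO[Si](C)(C)C(C)(C)C)ccc1OCOC | intermediate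
29 | gnetofuran A, (2R,3S) | COc1cc([C@@H]2Oc3c(OC)cc(/C=C/c4cc(O)cc(O)c4)cc3[C@H]2CO)ccc1O | target

## Step count and risks

Total: 18 steps. Longest linear sequence: 15 steps (1–4, 6–14, 17, 18).

**Step 10 (key step).** No alkynyl-ether-tethered diyne of exactly this kind has been cocyclised; the precedent is by analogy to ynamide and ether tethers. The most likely failure is consumption of the electron-poor propiolate by its own ruthenium-catalysed trimerisation, together with erosion of regiocontrol, while the hindered silyl alkynyl ether is slow to enter the metallacycle. The benzylic alkynyl ether would then rearrange thermally before it is used. Fallback: set out from 17 and use 3,3-diethoxyprop-1-yne, an electron-neutral and bulkier partner already at the aldehyde oxidation level, under the same ruthenium catalysis. This gives (2R,3S)-3-[(tert-butyldimethylsilyloxy)methyl]-5-(diethoxymethyl)-2-[3-methoxy-4-(methoxymethoxy)phenyl]-7-(triethylsilyl)-2,3-dihydrobenzofuran F1. ICl then gives the 7-iodo acetal F2, CuI/Cs2CO3/MeOH gives the 7-methoxy acetal F3, and pyridinium p-toluenesulfonate in acetone–water releases the aldehyde. The route is rejoined at 23, and steps 13 and 14 are skipped.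

**Step 6.** The most likely failure is poor facial selectivity at the electron-rich aromatic aldehyde, so that the carbinol epimer forms beside 11. Elimination of silyloxide from the propargylic tautomer of 10 is a second risk. The future C3 is not at risk, because it is fixed by chirality transfer. Fallback: set out from the mixture of 11 and its epimer, (1S,2S)-2-[(tert-butyldimethylsilyloxy)methyl]-1-[3-methoxy-4-(methoxymethoxy)phenyl]-4-(trimethylsilyl)but-3-yn-1-ol F4. Oxidise both with Dess–Martin periodinane to (S)-2-[(tert-butyldimethylsilyloxy)methyl]-1-[3-methoxy-4-(methoxymethoxy)phenyl]-4-(trimethylsilyl)but-3-yn-1-one F5. Reset the carbinol centre under reagent control by Corey–Bakshi–Shibata reduction ((S)-2-methyl-CBS-oxazaborolidine, BH3·SMe2, THF, −20 °C). The route is rejoined at 11.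

**Step 9.** The most likely failure is loss of the triethylsilyl group from the alkynyl ether terminus together with the trimethylsilyl group, if the alkoxy substituent narrows the rate difference. Fallback: set out from 13, generate 15 as in step 8 and trap it with TBSOTf to give (1R,2S)-2-[(tert-butyldimethylsilyloxy)methyl]-1-[(tert-butyldimethylsilyl)ethynyloxy]-1-[3-methoxy-4-(methoxymethoxy)phenyl]-4-(trimethylsilyl)but-3-yne F6. Its silyl group is inert to carbonate in methanol, so desilylation gives the terminal alkyne F7. Cocyclisation with 18 gives methyl (2R,3S)-7-(tert-butyldimethylsilyl)-3-[(tert-butyldimethylsilyloxy)methyl]-2-[3-methoxy-4-(methoxymethoxy)phenyl]-2,3-dihydrobenzofuran-5-carboxylate F8. ipso-Iodination with ICl, slower and run at 0 °C to rt, rejoins the route at 20.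

**Step 11.** The most likely failure is competing electrophilic iodination of a C–H position on the methoxy/methoxymethoxy ring, because C7 is deactivated by the meta ester. Fallback: set out from 19 and reduce the ester first (i-Bu2AlH) to [(2R,3S)-3-[(tert-butyldimethylsilyloxy)methyl]-2-[3-methoxy-4-(methoxymethoxy)phenyl]-7-(triethylsilyl)-2,3-dihydrobenzofuran-5-yl]methanol F9. Its C7 is no longer deactivated. ICl with NaHCO3 at −78 °C gives the 7-iodo benzylic alcohol F10, and CuI/Cs2CO3/MeOH rejoins the route at 22.

**Step 18.** The most likely failure is acid-promoted ionisation at C2 with capture by methanol, or cationic oligomerisation of the electron-rich stilbene, while three acetal ethers are being removed. Fallback: set out from 23, where no stilbene is present, and change to fluoride-labile protection.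
- HCl/MeOH on 23 gives (2R,3S)-2-(4-hydroxy-3-methoxyphenyl)-3-(hydroxymethyl)-7-methoxy-2,3-dihydrobenzofuran-5-carbaldehyde F11.
- TBSCl/imidazole gives the bis-silyl aldehyde F12.
- Phosphonate 26 is converted by HCl/MeOH into diethyl (3,5-dihydroxybenzyl)phosphonate F13 and by TBSCl/imidazole into diethyl [3,5-bis(tert-butyldimethylsilyloxy)benzyl]phosphonate F14.
- KN(SiMe3)2 gives its potassium carbanion F15, which with F12 gives the tetrasilyl (E)-stilbene F16.
- Bu4NF buffered with AcOH in THF at 0 °C rejoins the route at 29.

## Further compounds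

F1 | step 10 | (2R,3S)-3-[(tert-butyldimethylsilyloxy)methyl]-5-(diethoxymethyl)-2-[3-methoxy-4-(methoxymethoxy)phenyl]-7-(triethylsilyl)-2,3-dihydrobenzofuran | COc1cc([C@@H]2Oc3c([Si](CC)(CC)CC)cc(C(OCC)OCC)cc3[C@H]2CO[Si](C)(C)C(C)(C)C)ccc1OCOC
F2 | step 10 | (2R,3S)-3-[(tert-butyldimethylsilyloxy)methyl]-5-(diethoxymethyl)-7-iodo-2-[3-methoxy-4-(methoxymethoxy)phenyl]-2,3-dihydrobenzofuran | COc1cc([C@@H]2Oc3c(I)cc(C(OCC)OCC)cc3[C@H]2CO[Si](C)(C)C(C)(C)C)ccc1OCOC
F3 | step 10 | (2R,3S)-3-[(tert-butyldimethylsilyloxy)methyl]-5-(diethoxymethyl)-7-methoxy-2-[3-methoxy-4-(methoxymethoxy)phenyl]-2,3-dihydrobenzofuran | COc1cc([C@@H]2Oc3c(OC)cc(C(OCC)OCC)cc3[C@H]2CO[Si](C)(C)C(C)(C)C)ccc1OCOC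
F4 | step 6 | (1S,2S)-2-[(tert-butyldimethylsilyloxy)methyl]-1-[3-methoxy-4-(methoxymethoxy)phenyl]-4-(trimethylsilyl)but-3-yn-1-ol (syn) | COc1cc([C@@H](O)[C@@H](C#C[Si](C)(C)C)CO[Si](C)(C)C(C)(C)C)ccc1OCOC
F5 | step 6 | (S)-2-[(tert-butyldimethylsilyloxy)methyl]-1-[3-methoxy-4-(methoxymethoxy)phenyl]-4-(trimethylsilyl)but-3-yn-1-one | COc1cc(C(=O)[C@@H](C#C[Si](C)(C)C)CO[Si](C)(C)C(C)(C)C)ccc1OCOC
F6 | step 9 | (1R,2S)-2-[(tert-butyldimethylsilyloxy)methyl]-1-[(tert-butyldimethylsilyl)ethynyloxy]-1-[3-methoxy-4-(methoxymethoxy)phenyl]-4-(trimethylsilyl)but-3-yne | COc1cc([C@H](OC#C[Si](C)(C)C(C)(C)C)[C@@H](C#C[Si](C)(C)C)CO[Si](C)(C)C(C)(C)C)ccc1OCOC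
F7 | step 9 | (1R,2S)-2-[(tert-butyldimethylsilyloxy)methyl]-1-[(tert-butyldimethylsilyl)ethynyloxy]-1-[3-methoxy-4-(methoxymethoxy)phenyl]but-3-yne | COc1cc([C@H](OC#C[Si](C)(C)C(C)(C)C)[C@@H](C#C)CO[Si](C)(C)C(C)(C)C)ccc1OCOC
F8 | step 9 | methyl (2R,3S)-7-(tert-butyldimethylsilyl)-3-[(tert-butyldimethylsilyloxy)methyl]-2-[3-methoxy-4-(methoxymethoxy)phenyl]-2,3-dihydrobenzofuran-5-carboxylate | COc1cc([C@@H]2Oc3c([Si](C)(C)C(C)(C)C)cc(C(=O)OC)cc3[C@H]2CO[Si](C)(C)C(C)(C)C)ccc1OCOC
F9 | step 11 | [(2R,3S)-3-[(tert-butyldimethylsilyloxy)methyl]-2-[3-methoxy-4-(methoxymethoxy)phenyl]-7-(triethylsilyl)-2,3-dihydrobenzofuran-5-yl]methanol | COc1cc([C@@H]2Oc3c([Si](CC)(CC)CC)cc(CO)cc3[C@H]2CO[Si](C)(C)C(C)(C)C)ccc1OCOC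
F10 | step 11 | [(2R,3S)-3-[(tert-butyldimethylsilyloxy)methyl]-7-iodo-2-[3-methoxy-4-(methoxymethoxy)phenyl]-2,3-dihydrobenzofuran-5-yl]methanol | COc1cc([C@@H]2Oc3c(I)cc(CO)cc3[C@H]2CO[Si](C)(C)C(C)(C)C)ccc1OCOC
F11 | step 18 | (2R,3S)-2-(4-hydroxy-3-methoxyphenyl)-3-(hydroxymethyl)-7-methoxy-2,3-dihydrobenzofuran-5-carbaldehyde | COc1cc([C@@H]2Oc3c(OC)cc(C=O)cc3[C@H]2CO)ccc1O
F12 | step 18 | (2R,3S)-2-[4-(tert-butyldimethylsilyloxy)-3-methoxyphenyl]-3-[(tert-butyldimethylsilyloxy)methyl]-7-methoxy-2,3-dihydrobenzofuran-5-carbaldehyde | COc1cc([C@@H]2Oc3c(OC)cc(C=O)cc3[C@H]2CO[Si](C)(C)C(C)(C)C)ccc1O[Si](C)(C)C(C)(C)C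
F13 | step 18 | diethyl (3,5-dihydroxybenzyl)phosphonate | CCOP(=O)(Cc1cc(O)cc(O)c1)OCC
F14 | step 18 | diethyl [3,5-bis(tert-butyldimethylsilyloxy)benzyl]phosphonate | CCOP(=O)(Cc1cc(O[Si](C)(C)C(C)(C)C)cc(O[Si](C)(C)C(C)(C)C)c1)OCC
F15 | step 18 | potassium salt of the benzylic carbanion of F14 | CCOP(=O)([CH-]c1cc(O[Si](C)(C)C(C)(C)C)cc(O[Si](C)(C)C(C)(C)C)c1)OCC.[K+]
F16 | step 18 | (2R,3S)-5-{(E)-2-[3,5-bis(tert-butyldimethylsilyloxy)phenyl]vinyl}-2-[4-(tert-butyldimethylsilyloxy)-3-methoxyphenyl]-3-[(tert-butyldimethylsilyloxy)methyl]-7-methoxy-2,3-dihydrobenzofuran | COc1cc([C@@H]2Oc3c(OC)cc(/C=C/c4cc(O[Si](C)(C)C(C)(C)C)cc(O[Si](C)(C)C(C)(C)C)c4)cc3[C@H]2CO[Si](C)(C)C(C)(C)C)ccc1O[Si](C)(C)C(C)(C)C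
A1 | alternative 1 | (R)-6-bromo-8-methoxy-2-[3-methoxy-4-(methylsulfonyloxy)phenyl]chroman-4-one | COc1cc([C@H]2CC(=O)c3cc(Br)cc(OC)c3O2)ccc1OS(C)(=O)=O
A2 | alternative 1 | methyl (2R,3R)-5-bromo-7-methoxy-2-[3-methoxy-4-(methylsulfonyloxy)phenyl]-2,3-dihydrobenzofuran-3-carboxylate (trans) | COc1cc([C@@H]2Oc3c(OC)cc(Br)cc3[C@H]2C(=O)OC)ccc1OS(C)(=O)=O
A3 | alternative 2 | 2-(7-methoxybenzofuran-5-yl)-1,3-dioxolane | COc1cc(C2OCCO2)cc2ccoc12
A4 | alternative 2 | 2-[4-(tert-butyldimethylsilyloxy)-3-methoxyphenyl]-4,4,5,5-tetramethyl-1,3,2-dioxaborolane | COc1cc(B2OC(C)(C)C(C)(C)O2)ccc1O[Si](C)(C)C(C)(C)C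
A5 | alternative 2 | allyl acetate | CC(=O)OCC=C
A6 | alternative 2 | 3-allyl-2-[4-(tert-butyldimethylsilyloxy)-3-methoxyphenyl]-5-(1,3-dioxolan-2-yl)-7-methoxy-2-(4,4,5,5-tetramethyl-1,3,2-dioxaborolan-2-yl)-2,3-dihydrobenzofuran (aryl and allyl trans) | COc1cc([C@]2(B3OC(C)(C)C(C)(C)O3)Oc3c(OC)cc(C4OCCO4)cc3[C@H]2CC=C)ccc1O[Si](C)(C)C(C)(C)C
A7 | alternative 3 | 4-bromo-2-[(S)-1-(tert-butyldimethylsilyloxy)-3-(4-hydroxy-3-methoxyphenyl)propan-2-yl]-6-methoxyphenol | COc1cc(C[C@H](CO[Si](C)(C)C(C)(C)C)c2cc(Br)cc(OC)c2O)ccc1O
A8 | alternative 3 | trans-5-bromo-3-[(tert-butyldimethylsilyloxy)methyl]-2-(4-hydroxy-3-methoxyphenyl)-7-methoxy-2,3-dihydrobenzofuran | COc1cc([C@@H]2Oc3c(OC)cc(Br)cc3[C@H]2CO[Si](C)(C)C(C)(C)C)ccc1O
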